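Slowness is what I look for first in a chain of steps. Here four flasks of one recipe, at four temperatures, each get 2.0 h, and I want to know which holds the most target.

    substrate + coupling partner → intermediate A (k1 = 0.022 M⁻¹ s⁻¹, Ea1 = 47.0 kJ mol⁻¹)
    second reagent + intermediate A → intermediate B (k2 = 0.045 M⁻¹ s⁻¹, Ea2 = 50.0 kJ mol⁻¹)
    third reagent + intermediate B → target (k3 = 0.0034 M⁻¹ s⁻¹, Ea3 = 56.0 kJ mol⁻¹)
    substrate + second reagent → side product (k4 = 0.042 M⁻¹ s⁻¹, Ea4 = 58.0 kJ mol⁻¹)
    coupling partner ⇌ dormant form (K5 = 0.32, k5 = 2.5 × 10⁻⁴ s⁻¹, Ea5 = 99.0 kJ mol⁻¹, ΔH5 = −12.0 kJ mol⁻¹)
    (constants at 70 °C)

the same everywhere: substrate 0.020 M; coupling partner 1.05 equiv; second reagent 1.50 equiv; third reagent 0.900 equiv; time 2.0 h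

| run | temperature |
|---|---|
| Friday's | 45 °C |
| Sunday's | 20 °C |
| Monday's | 70 °C |
| Saturday's | 95 °C |

- constants are those at 70 °C; use the activation energies and enthalpies for any other temperature

1. the flask that comes out highest in amount of target, in percent of the substrate charged, or "all alike" when all lie within 1.5 percentage points (Friday's / Sunday's / Monday's / Saturday's / all alike)
2. target at the end, in percent of the substrate charged, Friday's
3. target at the end, in percent of the substrate charged, Sunday's
4. target at the end, in percent of the substrate charged, Monday's
5. target at the end, in percent of the substrate charged, Saturday's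

I follow one substrate molecule through two gates. At the first it meets either coupling partner, which leads on to intermediate A, or second reagent, which ends in side product. Both rates carry c(substrate), so it cancels, and what remains is a selectivity. I call it the fork chance: the rate constant of the good road times c(coupling partner), over that same term plus the rate constant of the loss times c(second reagent), taken at the charge and at the flask's temperature. For Sunday's flask this fork chance is 41.4%.

The second gate is the last step, whose constant 0.0034 M⁻¹ s⁻¹ is the smallest of the second-order ones, so I treat it as the rate-limiting step. A molecule standing at intermediate B then passes with a gate chance of one minus exp(−constant × c(third reagent) × time), with c(third reagent) at its charge of 0.0180 M.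

| Flask | Fork chance | Gate chance | Product |
|---|---|---|---|
| Sunday's, 20 °C | 41.4% | 1.54% | 0.637% |
| Friday's, 45 °C | 33.2% | 8.99% | 2.98% |
| Monday's, 70 °C | 26.8% | 35.6% | 9.56% |
| Saturday's, 95 °C | 22.0% | 81.2% | 17.9% |

Reading down the second column, heating costs a factor of 1.88 in fork chance, since the loss has the higher activation energy by 11.0 kJ mol⁻¹. Reading down the third, it gains a factor of 52.7, which is far more. So the product climbs with temperature and my choice is Saturday's. I expect the last column to run high, though: the gate chance grants the whole time at intermediate B, and a molecule has to get there first.

The forecast also names Saturday's, with 0.015%, 0.8%, 7% and 16% for Sunday's, Friday's, Monday's and Saturday's, on the ground that “the hottest flask wins clearly even with its poorer selectivity”.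

The flasks give 0.0177%, 0.827%, 7.02% and 17.5% in that order, so Saturday's leads. Saturday's flask stands just under its product in my table, while Sunday's stands 36.0 times under its own. At the end of Sunday's flask, substrate goes to side product 1.4 times as fast as to intermediate A. The neighbour like Sunday's flask but with 0.0050 M of substrate keeps the equivalents, so its fork chance stays 41.4%. In that neighbour, with 89% of the substrate still there at the end, 4.34% intermediate A and 0.269% intermediate B stand against 6.52% side product, so the road through intermediate A holds 41.4% of the substrate that has reacted, with target at 0%.

All constants were drawn at random within sensible limits; what happens was integrated by code.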